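## The problem

CNP0207547.1 is a cis-fused pterocarpan, (6aS,11aS). Its benzene ring A carries three oxygen heterocycles: the pyran ring B (O5, C6H2), the dihydrofuran ring C (O11) that joins it to the methoxybenzene ring D, and a 2,2-dimethyldihydropyran ring E fused across C1–C2 with its oxygen on C1. Ring A is thus a fully differentiated phloroglucinol: one oxygen is in ring E (C1), one is a free phenol (C3) and one is O5 (C4a); C11b carries C11a and C4 stays unsubstituted. The only stereocentres, C6a and C11a, are adjacent at the B/C fusion. A trans-fused junction is out of reach, so C6a dictates C11a whenever ring C is closed last, and the real task is the single benzylic centre C6a. C11a is a benzylic ether carbon ortho or para to all three ring A oxygens: it ionizes under mild acid, and the cation can lose H6a to give an achiral isoflav-3-ene. The free C3 phenol para to C11b (quinone methide formation), the tertiary aryl ether of ring E and the open, very nucleophilic C4 position also forbid strong acid, hot base and unselective electrophiles late in the route. The opening lies in ring B: O5–C6H2 is an aryloxymethyl unit at the formaldehyde oxidation level, C6a–C11a is the two-carbon unit of an arylacetaldehyde enol ether, and C11b is the nucleophilic carbon ortho to O5. Ring B can therefore be read as a formal [4+2] adduct of an aryl oxocarbenium ion and an enol ether whose oxygen on C11a is later exchanged for O11.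

## Retrosynthesis

**22 to 21 (O–Si).** The last operation is removal of a triisopropylsilyl group from the C3 oxygen. The silyl ether is kept to the end because the free phenol para to C11b would make every acidic step before it a quinone methide problem. The same bulky group is needed earlier as a steric shield for C4.

**21 to 18 (O11–C11a, ring C).** Ring C is opened at the benzylic C–O bond, giving a 3-aryl-4-alkoxychroman 18 whose ring D oxygen is benzylated and whose C11a oxygen carries a cyclohexyl group. Cutting here rather than at O5–C6 uses the lability of C11a as an asset: the C11a ether ionizes easily, the ring D oxygen can only close cis to the C6a hydrogen, and the configuration at C11a in 18 is irrelevant. A single Lewis acid, BCl3, should cleave the benzyl ether and trigger the closure, so two protecting-group operations collapse into one. The forward step must avoid proton loss from the cation, which would erase C6a.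

**18 to 10 and 15 (C6–C6a and C11a–C11b, ring B).** This is the key disconnection. Ring B is divided into the aryloxymethyl chloride 10 (rings A and E with O5 and C6) and the enol ether 15 (ring D with C6a and C11a). Against a cut at O5–C6 or at C6a–C6b, it removes two skeletal bonds and the only independent stereocentre at once, and both fragments are simple arenes. The forward reaction must do three things. The cation from 10 must add to the aryl-bearing carbon of 15 from one face, which asks for a chiral group on the enol oxygen and a defined alkene geometry. The new oxocarbenium ion must be captured by C11b and not by C4, which the silyl ether next to C4 should ensure. The cross-reaction must also beat self-condensation of a very electron-rich cation precursor.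

**15 to 13 and 14 (enol C–O).** The enol ether is cut at the vinyl C–O bond to give the (E)-vinyl iodide 13 and (1R,2S)-2-phenylcyclohexanol 14. A Wittig construction of the C=C bond would be shorter on paper but gives mixtures of geometric isomers. Because the two isomers would deliver opposite configurations at C6a from the same shielded face, a stereoretentive copper-catalysed C–O coupling is preferred.

**13 to 12 to 11.** The vinyl iodide comes from aldehyde 12 by a one-carbon iodo-olefination, and 12 from commercial 2-hydroxy-4-methoxybenzaldehyde 11 by benzylation. Ring D is bought complete, with its methoxy group in place.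

**10 to 9 to 8 (C–Cl, O–Si).** The chloromethyl ether is traced to the methylsulfanylmethyl ether 9, the standard precursor of aryl chloromethyl ethers, and 9 to phenol 8 by silylation. The forward chlorination has to occur at sulfur faster than on ring A.

**8 to 5 to 4 to 1 and 2 (differentiating the ring A oxygens).** The two phenols of a 2,2-dimethylchroman-5,7-diol differ only in hindrance, and a bulky silyl chloride would go to the wrong one (the future O5). The chroman is therefore drawn from chromanone 4, made in one step from phloroglucinol 1 and 3-methylbut-2-enoic acid 2. In 4 the C4 carbonyl ties up the 5-OH by hydrogen bonding, so the 7-OH, the future O5, is alkylated selectively to give 5. Reductive removal of the carbonyl oxygen then gives 8 with the correct oxygen free for silylation. The carbonyl thus serves as a traceless regiochemical control element.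

## Roads not taken

**Alternative 1:** Ring C would be closed at C6a–C11a by carbene C–H insertion. The ring D aryldiazoacetate A1, whose ortho oxygen carries the ring A benzyl group, would be decomposed by Rh2(S-PTTL)4 (dirhodium tetrakis[N-phthaloyl-(S)-tert-leucinate]) to the cis-dihydrobenzofuran ester A2. Ester reduction, desilylation and a Mitsunobu closure between O5 and C6 would complete ring B.
- Merits: the step is catalytic and enantioselective, sets both stereocentres in their cis relation, and belongs to a reaction type with direct precedent on aryl benzyl ethers. In precedent and in catalyst control it is better than the chosen plan, which rests on an unproven annulation and a stoichiometric auxiliary.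
- Weak points for this target: the C–H bond to be inserted sits on a benzyl group with both ortho positions substituted and a trioxygenated ring, so approach of the carbene is hindered and hydride transfer or attack on the arene can compete. The cis ester in A2 is epimerizable at C6a under the basic desilylation. A1 needs a one-carbon substituent at C11b, which brings back the C11b against C4 problem as a formylation. C6 arrives as an ester and must be reduced.
- Comparison: the chosen plan sets against this a more convergent assembly, a C6 that enters at the right oxidation level, and a C11a that needs no control. Its route is several steps shorter.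

**Alternative 2:** Ring B would be formed by C11a–C11b and O5–C6 bond formation between the free chromanol A4 and 6-methoxybenzofuran-3-carbaldehyde A3 under a chiral diarylprolinol silyl ether. The ring A carbon ortho to the phenol would add to C2 of the benzofuran iminium ion and the phenol would close the lactol A5. Deoxygenation at C6 and desilylation would follow.
- Merits: if it worked it would be the shortest route by a wide margin, with no auxiliary and ring D and ring C bought as one heteroarene. In step economy it beats the chosen plan.
- Weak points: the conjugate addition must break the aromaticity of the furan at a carbon that already bears oxygen, so the acceptor is poor and the equilibrium unfavourable. The open hydroxy aldehyde form of A5 can revert by β-elimination of the O11 phenoxide and regain the benzofuran. C6a is α to the masked aldehyde and can epimerize. Removal of the lactol hydroxyl by ionic reduction needs a Lewis acid that would ionize C11a–O11 at least as readily. A4 offers two ortho carbons.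
- Comparison: the chosen plan has one unprecedented feature where this has two, and its ring closure is made irreversible by proton loss from ring A.

**Alternative 3:** Ring D would be built last by an intramolecular Diels–Alder reaction of a 5-bromo-2-pyrone tethered through O11 to a cis-3-ethynylchroman, A6. Loss of CO2 would give the 9-bromo pterocarpan A7. Copper-catalysed methoxylation and desilylation would follow.
- Merits: the regiochemistry of ring D is fixed by the tether, rings C and D close together, and no ring D phenol protecting group is needed. In that last respect it is cleaner than the chosen plan.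
- Weak points: both stereocentres and ring B must already be present in A6, so the central problem is only moved to an earlier stage. The C11a–O bond in A6 joins a trioxygenated benzylic carbon to a pyranol that is a good leaving group, and the cycloaddition needs prolonged heating, so ionization and elimination are likely. Ring D arrives as a bromide, and the pyrone fragment costs several steps.
- Comparison: the chosen plan takes ring D intact from a commercial aldehyde and reaches C6a in the same step that builds ring B.

Key step: step 9

Assumption: the facial sense in step 9 is assigned from the s-trans conformer of the (E)-enol ether 15, with the carbinol C–H eclipsing the enol C–O bond. On this model the (1R,2S)-alcohol 14 leads to (6aS). If the sense proves opposite, the (1S,2R)-alcohol, equally available, would be used in the same steps.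

## Route

Step 1
Reactants: 1 phloroglucinol; 2 3-methylbut-2-enoic acid
Product: 4 5,7-dihydroxy-2,2-dimethylchroman-4-one, via aryl enone 3 (not isolated)
Conditions: MeSO3H, P2O5, 70 °C
Reagents that add atoms: none
Why: Friedel–Crafts acylation of the symmetrical triol (every ring carbon is equivalent) followed by oxa-Michael closure of enone 3; the acyl group deactivates the ring against a second acylation.

Step 2
Reactants: 4 5,7-dihydroxy-2,2-dimethylchroman-4-one
Product: 5 5-hydroxy-2,2-dimethyl-7-[(methylsulfanyl)methoxy]chroman-4-one
Conditions: MeSCH2Cl (1.1 equiv), K2CO3 (1.1 equiv), NaI (cat.), DMF, 0 °C to rt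
Reagents that add atoms: chloromethyl methyl sulfide, CSCCl
Why: Williamson etherification; the 5-OH is held in a hydrogen bond to the C4 carbonyl, so one equivalent of base and electrophile should react at the more acidic, unhindered 7-OH, the oxygen that becomes O5.

Step 3
Reactants: 5 5-hydroxy-2,2-dimethyl-7-[(methylsulfanyl)methoxy]chroman-4-one
Product: 8 2,2-dimethyl-7-[(methylsulfanyl)methoxy]chroman-5-ol, via aryl ethyl carbonate 6 (not isolated), via ortho-quinone methide 7 (not isolated)
Conditions: ClCO2Et, Et3N, THF, 0 °C; filtration; then NaBH4, THF/H2O, 0 °C to rt
Reagents that add atoms: none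
Why: Known reductive deoxygenation of ortho-acylphenols through their ethyl carbonates: hydride reduces the ketone of 6, the carbonate shifts to the benzylic oxygen and is expelled to give quinone methide 7, which a second hydride reduces to the CH2 group; the neutral to basic medium spares the O,S-acetal.

Step 4
Reactants: 8 2,2-dimethyl-7-[(methylsulfanyl)methoxy]chroman-5-ol
Product: 9 2,2-dimethyl-7-[(methylsulfanyl)methoxy]-5-[(triisopropylsilyl)oxy]chroman
Conditions: i-Pr3SiCl, imidazole, DMF, 40 °C
Reagents that add atoms: chlorotriisopropylsilane, CC(C)[Si](Cl)(C(C)C)C(C)C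
Why: Silylation of the one remaining phenol; the O,S-acetal is inert, and the bulky silyl ether is placed next to the future C4, where it is needed as a shield in step 9.

Step 5
Reactants: 9 2,2-dimethyl-7-[(methylsulfanyl)methoxy]-5-[(triisopropylsilyl)oxy]chroman
Product: 10 7-(chloromethoxy)-2,2-dimethyl-5-[(triisopropylsilyl)oxy]chroman
Conditions: SO2Cl2 (1.0 equiv), CH2Cl2, −78 °C; then cyclohexene, −78 to 0 °C; concentrated and used crude
Reagents that add atoms: sulfuryl chloride, O=S(=O)(Cl)Cl
Why: Known conversion of methylsulfanylmethyl ethers into chloromethyl ethers by chlorination at sulfur and collapse of the O,S-acetal with loss of MeSCl; attack at sulfur should be far faster than chlorination of ring A at −78 °C with one equivalent, and cyclohexene takes up MeSCl before it can sulfenylate the ring.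

Step 6
Reactants: 11 2-hydroxy-4-methoxybenzaldehyde
Product: 12 2-(benzyloxy)-4-methoxybenzaldehyde
Conditions: BnBr, K2CO3, DMF, rt
Reagents that add atoms: benzyl bromide, BrCc1ccccc1
Why: Williamson etherification of the phenol; benzyl is chosen because the Lewis acid of step 10 removes it under the conditions that close ring C.

Step 7
Reactants: 12 2-(benzyloxy)-4-methoxybenzaldehyde
Product: 13 2-(benzyloxy)-1-[(E)-2-iodoethenyl]-4-methoxybenzene
Conditions: CHI3, CrCl2, THF, 0 °C to rt
Reagents that add atoms: iodoform, IC(I)I
Why: Takai olefination: the iodine-bearing gem-dichromium reagent formed from CHI3 and CrCl2 adds to the aldehyde, and anti elimination from the adduct should give the (E)-vinyl iodide; the aryl ethers are inert.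

Step 8
Reactants: 13 2-(benzyloxy)-1-[(E)-2-iodoethenyl]-4-methoxybenzene; 14 (1R,2S)-2-phenylcyclohexan-1-ol
Product: 15 2-(benzyloxy)-4-methoxy-1-[(E)-2-{[(1R,2S)-2-phenylcyclohexyl]oxy}ethenyl]benzene
Conditions: CuI (10 mol %), 3,4,7,8-tetramethyl-1,10-phenanthroline (20 mol %), Cs2CO3, toluene, 80 °C
Reagents that add atoms: none
Why: Ullmann-type C–O coupling of a vinyl iodide with an alcohol, which proceeds with retention of alkene geometry; the carbinol C–O bond of 14 is not broken, so (E) and (1R,2S) should both be carried into 15.

Step 9
Reactants: 10 7-(chloromethoxy)-2,2-dimethyl-5-[(triisopropylsilyl)oxy]chroman; 15 2-(benzyloxy)-4-methoxy-1-[(E)-2-{[(1R,2S)-2-phenylcyclohexyl]oxy}ethenyl]benzene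
Product: 18 (9S)-9-[2-(benzyloxy)-4-methoxyphenyl]-2,2-dimethyl-10-{[(1R,2S)-2-phenylcyclohexyl]oxy}-5-[(triisopropylsilyl)oxy]-3,4,9,10-tetrahydro-2H,8H-pyrano[2,3-f]chromene (C11a epimers), via aryloxymethyl cation 16 (not isolated), via C11a oxocarbenium ion 17 (not isolated)
Conditions: SnCl4 (1.1 equiv), 2,6-di-tert-butyl-4-methylpyridine (1.2 equiv), 4 Å molecular sieves, CH2Cl2 (0.02 M), −78 °C; 15 (1.5 equiv) present before SnCl4 is added; aqueous NaHCO3 quench at −78 °C
Reagents that add atoms: none
Why: Proposed new method: SnCl4 abstracts chloride from 10 to give cation 16, which is attacked by the aryl-bearing carbon of 15 (C6–C6a) because only this regiochemistry leaves the charge on the alkoxy-substituted carbon (17); the ring A carbon ortho to O5 then adds to C11a (C11a–C11b) and the proton goes to the hindered pyridine. The closest known reaction type is the SnCl4-promoted oxa-Povarov annulation of aryl oxocarbenium ions with alkenes to chromans, together with auxiliary-controlled additions to trans-2-phenylcyclohexyl enol ethers; new are the unsubstituted, formaldehyde-derived cation, the β-aryl enol ether as partner and the auxiliary control. Ring B is the only ring closed, by a six-membered intramolecular Friedel–Crafts alkylation in which the arene attacks the oxocarbenium carbon and the C=O bond stays outside the new ring (6-exo-trig at the electrophile). C6a is set in the first bond formation: in the s-trans conformer of 15 with the carbinol C–H eclipsing the enol C–O bond, the phenyl-bearing carbon of the (1R,2S)-cyclohexyl group lies under one face of the (E)-double bond, so 16 should add to the other face, which corresponds to (6aS); the (Z)-isomer would give the opposite configuration from the same face, hence the need for geometric purity. C11a forms without control and is carried on as both epimers, since step 10 ionizes and re-sets it. Site selectivity between C11b and C4, both ortho to O5, is expected from the triisopropylsilyl ether flanking C4, whereas C11b is flanked only by the tied-back ring E oxygen. The cross-reaction must beat Friedel–Crafts attack of 16 on a second molecule of 10 and cationic oligomerization of 15; high dilution, the excess of 15, −78 °C and the proton trap serve this, and the intramolecular closure of 17 should outrun its addition to a further enol ether.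

Step 10
Reactants: 18 the 3-aryl-4-alkoxychroman from step 9 (both C11a epimers)
Product: 21 (6aS,11aS)-3-O-triisopropylsilyl ether of the target pterocarpan, via debenzylated phenol 19 (not isolated), via C11a benzylic cation 20 (not isolated)
Conditions: BCl3 (2.5 equiv), C6Me5H (3 equiv), CH2Cl2, −78 °C; MeOH then aqueous NaHCO3 quench at −78 °C
Reagents that add atoms: none
Why: BCl3 with pentamethylbenzene as a non-basic benzyl cation trap cleaves the aryl benzyl ether (19) and ionizes the C11a ether, which is benzylic to the trioxygenated ring A (20); the ring D oxygen closes ring C by 5-exo attack on the planar cation, and because a trans B/C junction is out of reach C6a alone fixes C11a as (S), so both epimers of 18 converge. If ionization precedes debenzylation, the benzyl ether oxygen closes the ring and the benzyl group is lost afterwards with the same outcome; the methyl ether, the silyl ether and ring E should be inert to BCl3 at −78 °C. The reaction types are Lewis-acid debenzylation and SN1 cycloetherification, as in the acid-induced closure of 2'-hydroxyisoflavan-4-ols to pterocarpans.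

Step 11
Reactants: 21 (6aS,11aS)-3-O-triisopropylsilyl ether of the target pterocarpan
Product: 22 CNP0207547.1, the (6aS,11aS)-cis-pterocarpan with OH on C3, OMe on C9 and the 2,2-dimethyldihydropyran ring E fused at C1–C2 (ring oxygen on C1)
Conditions: Bu4NF, AcOH, THF, 0 °C
Reagents that add atoms: none
Why: Fluoride cleaves the aryl silyl ether; buffering with acetic acid keeps the liberated phenoxide, which is para to C11b, from opening ring C through a quinone methide, so neither stereocentre should be touched.

## Compound list

1 | phloroglucinol (benzene-1,3,5-triol) | Oc1cc(O)cc(O)c1 | starting material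
2 | 3-methylbut-2-enoic acid | CC(C)=CC(=O)O | starting material
3 | 3-methyl-1-(2,4,6-trihydroxyphenyl)but-2-en-1-one | CC(C)=CC(=O)c1c(O)cc(O)cc1O | intermediate (not isolated)
4 | 5,7-dihydroxy-2,2-dimethylchroman-4-one | CC1(C)CC(=O)c2c(O)cc(O)cc2O1 | intermediate
5 | 5-hydroxy-2,2-dimethyl-7-[(methylsulfanyl)methoxy]chroman-4-one | CSCOc1cc(O)c2C(=O)CC(C)(C)Oc2c1 | intermediate
6 | ethyl 2,2-dimethyl-7-[(methylsulfanyl)methoxy]-4-oxochroman-5-yl carbonate | CCOC(=O)Oc1cc(OCSC)cc2OC(C)(C)CC(=O)c12 | intermediate (not isolated)
7 | 2,2-dimethyl-7-[(methylsulfanyl)methoxy]-2,3-dihydro-5H-chromen-5-one (ortho-quinone methide) | CSCOC1=CC(=O)C2=CCC(C)(C)OC2=C1 | intermediate (not isolated)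
8 | 2,2-dimethyl-7-[(methylsulfanyl)methoxy]chroman-5-ol | CSCOc1cc(O)c2CCC(C)(C)Oc2c1 | intermediate
9 | 2,2-dimethyl-7-[(methylsulfanyl)methoxy]-5-[(triisopropylsilyl)oxy]chroman | CSCOc1cc(O[Si](C(C)C)(C(C)C)C(C)C)c2CCC(C)(C)Oc2c1 | intermediate
10 | 7-(chloromethoxy)-2,2-dimethyl-5-[(triisopropylsilyl)oxy]chroman | ClCOc1cc(O[Si](C(C)C)(C(C)C)C(C)C)c2CCC(C)(C)Oc2c1 | intermediate
11 | 2-hydroxy-4-methoxybenzaldehyde | COc1ccc(C=O)c(O)c1 | starting material
12 | 2-(benzyloxy)-4-methoxybenzaldehyde | COc1ccc(C=O)c(OCc2ccccc2)c1 | intermediate
13 | 2-(benzyloxy)-1-[(E)-2-iodoethenyl]-4-methoxybenzene | COc1ccc(/C=C/I)c(OCc2ccccc2)c1 | intermediate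
14 | (1R,2S)-2-phenylcyclohexan-1-ol (trans) | O[C@@H]1CCCC[C@H]1c1ccccc1 | starting material
15 | 2-(benzyloxy)-4-methoxy-1-[(E)-2-{[(1R,2S)-2-phenylcyclohexyl]oxy}ethenyl]benzene | COc1ccc(/C=C/O[C@@H]2CCCC[C@H]2c3ccccc3)c(OCc4ccccc4)c1 | intermediate
16 | ({2,2-dimethyl-5-[(triisopropylsilyl)oxy]chroman-7-yl}oxy)methylium (aryloxymethyl cation) | C=[O+]c1cc(O[Si](C(C)C)(C(C)C)C(C)C)c2CCC(C)(C)Oc2c1 | intermediate (not isolated)
17 | C11a oxocarbenium ion: O-[(1R,2S)-2-phenylcyclohexyl] oxonium of (2S)-2-[2-(benzyloxy)-4-methoxyphenyl]-3-(ring A aryloxy)propanal | COc1ccc(c(OCc2ccccc2)c1)[C@@H](COc1cc(O[Si](C(C)C)(C(C)C)C(C)C)c2CCC(C)(C)Oc2c1)C=[O+][C@@H]1CCCC[C@H]1c1ccccc1 | intermediate (not isolated)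
18 | (9S)-9-[2-(benzyloxy)-4-methoxyphenyl]-2,2-dimethyl-10-{[(1R,2S)-2-phenylcyclohexyl]oxy}-5-[(triisopropylsilyl)oxy]-3,4,9,10-tetrahydro-2H,8H-pyrano[2,3-f]chromene (C6a set as S, both C11a epimers) | COc1ccc(c(OCc2ccccc2)c1)[C@H]1COc2cc(O[Si](C(C)C)(C(C)C)C(C)C)c3CCC(C)(C)Oc3c2C1O[C@@H]4CCCC[C@H]4c5ccccc5 | intermediate
19 | debenzylated phenol: 18 with a free ring D hydroxyl in place of the benzyloxy group | COc1ccc(c(O)c1)[C@H]1COc2cc(O[Si](C(C)C)(C(C)C)C(C)C)c3CCC(C)(C)Oc3c2C1O[C@@H]4CCCC[C@H]4c5ccccc5 | intermediate (not isolated)
20 | C11a benzylic cation of 19 after loss of the cyclohexyloxy group | COc1ccc(c(O)c1)[C@H]1COc2cc(O[Si](C(C)C)(C(C)C)C(C)C)c3CCC(C)(C)Oc3c2[CH+]1 | intermediate (not isolated)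
21 | (6aS,11aS)-3-O-triisopropylsilyl ether of the target pterocarpan | COc1ccc2c(c1)O[C@@H]1c3c(cc(O[Si](C(C)C)(C(C)C)C(C)C)c4c3OC(C)(C)CC4)OC[C@H]21 | intermediate
22 | CNP0207547.1, (6aS,11aS)-cis-pterocarpan with OH on C3, OMe on C9 and a 2,2-dimethyldihydropyran ring E fused at C1–C2 (ring oxygen on C1) | COc1ccc2c(c1)O[C@@H]1c3c(cc(O)c4c3OC(C)(C)CC4)OC[C@H]21 | target

## Step count and risk

Total step count: 11. Longest linear sequence: 8 steps (steps 1 to 5, then 9 to 11); the enol ether branch is steps 6 to 8.

**Step 9 (key step, proposed new method).** The most likely failure is insufficient facial discrimination when 16 adds to 15. The phenyl shield of the auxiliary is remote from the aryl-bearing carbon in the s-trans conformer, and a second reactive conformer would expose the other face. Capture of 16 by ring A of another molecule is the second danger and is met within the step by dilution and the excess of 15. The fallback uses known chemistry. It sets out from 18, obtained with poor selectivity at C6a, and returns at 21. Solvolysis of the C11a ether with pyridinium p-toluenesulfonate in aqueous THF should give the isoflavan-4-ol F1. Oxidation with MnO2 should give the isoflavanone F2, whose C6a centre now equilibrates through the enol. Transfer hydrogenation with RuCl(p-cymene)[(S,S)-TsDPEN] in HCO2H/Et3N under dynamic kinetic resolution should give the cis-(S,S) alcohol F3, which is closed to 21 under the conditions of step 10. Control of C6a thus passes from the auxiliary to the catalyst.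

**Step 8.** The most likely failure is slow C–O coupling of the hindered secondary alcohol, so that base-induced loss of HI from 13 to the arylacetylene takes over. The fallback sets out from 14 and 12 and returns at 15. The alcohol 14 is converted with paraformaldehyde and Me3SiCl into the chloromethyl ether F4 and with PPh3 into the phosphonium salt F5. Its ylide (potassium tert-butoxide, THF) and aldehyde 12 should give 15 together with the (Z)-isomer F6 by Wittig olefination, and the isomers are separated by chromatography.

**Step 5.** The most likely failure is chlorination or methylsulfenylation of the very electron-rich ring A competing with reaction at sulfur. The fallback sets out from 9 and returns at 18. The methylsulfanylmethyl group is removed with AgNO3 and 2,6-lutidine in aqueous THF to give phenol F7, which is alkylated with bromomethyl acetate and i-Pr2NEt to the acetoxymethyl ether F8. SnCl4 should ionize this O,O-acetal to the same cation 16 in step 9, so that no chlorinating agent meets ring A.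

**Step 10.** The most likely failure is loss of H6a from cation 20 to the achiral isoflav-3-ene, which erodes the C6a configuration, or benzylation of C4 if ring closure and benzyl capture are slow. The fallback sets out from 18 and returns at 21 through 19 as an isolated compound. The benzyl ether is removed by hydrogenolysis (H2, Pd/C, EtOAc, trace Et3N) to give 19. Ring C is then closed with a catalytic amount of camphorsulfonic acid in CH2Cl2 at 0 °C, where the free phenol is already in place when the cation forms. No new compound arises.

## Further compounds

F1 | step 9 | 9-[2-(benzyloxy)-4-methoxyphenyl]-2,2-dimethyl-5-[(triisopropylsilyl)oxy]-3,4,9,10-tetrahydro-2H,8H-pyrano[2,3-f]chromen-10-ol (stereoisomer mixture) | COc1ccc(c(OCc2ccccc2)c1)C1COc2cc(O[Si](C(C)C)(C(C)C)C(C)C)c3CCC(C)(C)Oc3c2C1O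
F2 | step 9 | 9-[2-(benzyloxy)-4-methoxyphenyl]-2,2-dimethyl-5-[(triisopropylsilyl)oxy]-3,4,8,9-tetrahydro-2H,10H-pyrano[2,3-f]chromen-10-one (isoflavanone, configurationally labile at C6a) | COc1ccc(c(OCc2ccccc2)c1)C1COc2cc(O[Si](C(C)C)(C(C)C)C(C)C)c3CCC(C)(C)Oc3c2C1=O
F3 | step 9 | (9S,10S)-9-[2-(benzyloxy)-4-methoxyphenyl]-2,2-dimethyl-5-[(triisopropylsilyl)oxy]-3,4,9,10-tetrahydro-2H,8H-pyrano[2,3-f]chromen-10-ol (cis) | COc1ccc(c(OCc2ccccc2)c1)[C@H]1COc2cc(O[Si](C(C)C)(C(C)C)C(C)C)c3CCC(C)(C)Oc3c2[C@H]1O
F4 | step 8 | (1R,2S)-1-(chloromethoxy)-2-phenylcyclohexane | ClCO[C@@H]1CCCC[C@H]1c1ccccc1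
F5 | step 8 | triphenyl({[(1R,2S)-2-phenylcyclohexyl]oxy}methyl)phosphonium chloride | [Cl-].c1ccc(cc1)[P+](CO[C@@H]1CCCC[C@H]1c1ccccc1)(c1ccccc1)c1ccccc1
F6 | step 8 | 2-(benzyloxy)-4-methoxy-1-[(Z)-2-{[(1R,2S)-2-phenylcyclohexyl]oxy}ethenyl]benzene | COc1ccc(/C=C\O[C@@H]2CCCC[C@H]2c3ccccc3)c(OCc4ccccc4)c1
F7 | step 5 | 2,2-dimethyl-5-[(triisopropylsilyl)oxy]chroman-7-ol | Oc1cc(O[Si](C(C)C)(C(C)C)C(C)C)c2CCC(C)(C)Oc2c1
F8 | step 5 | ({2,2-dimethyl-5-[(triisopropylsilyl)oxy]chroman-7-yl}oxy)methyl acetate | CC(=O)OCOc1cc(O[Si](C(C)C)(C(C)C)C(C)C)c2CCC(C)(C)Oc2c1
F0 | step 10 | none | none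
A1 | alternative 1 | methyl 2-diazo-2-[2-({5,7-bis[(tert-butyldimethylsilyl)oxy]-2,2-dimethylchroman-8-yl}methoxy)-4-methoxyphenyl]acetate | COC(=O)C(=[N+]=[N-])c1ccc(OC)cc1OCc1c(O[Si](C)(C)C(C)(C)C)cc(O[Si](C)(C)C(C)(C)C)c2CCC(C)(C)Oc12
A2 | alternative 1 | methyl (2S,3R)-2-{5,7-bis[(tert-butyldimethylsilyl)oxy]-2,2-dimethylchroman-8-yl}-6-methoxy-2,3-dihydro-1-benzofuran-3-carboxylate (cis) | COc1ccc2c(c1)O[C@H](c1c(O[Si](C)(C)C(C)(C)C)cc(O[Si](C)(C)C(C)(C)C)c3c1OC(C)(C)CC3)[C@@H]2C(=O)OC
A3 | alternative 2 | 6-methoxy-1-benzofuran-3-carbaldehyde | COc1ccc2c(C=O)coc2c1
A4 | alternative 2 | 2,2-dimethyl-5-[(triisopropylsilyl)oxy]chroman-7-ol | Oc1cc(O[Si](C(C)C)(C(C)C)C(C)C)c2CCC(C)(C)Oc2c1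
A5 | alternative 2 | cis-pterocarpan C6 lactol with the ring fusion of the target, ring A phenol as triisopropylsilyl ether (anomeric mixture) | COc1ccc2c(c1)O[C@@H]1c3c(cc(O[Si](C(C)C)(C(C)C)C(C)C)c4c3OC(C)(C)CC4)OC(O)[C@H]21
A6 | alternative 3 | 5-bromo-3-{[cis-9-ethynyl-2,2-dimethyl-5-[(triisopropylsilyl)oxy]-3,4,9,10-tetrahydro-2H,8H-pyrano[2,3-f]chromen-10-yl]oxy}-2H-pyran-2-one, configured as in the target | O=c1occ(Br)cc1O[C@@H]1c2c(cc(O[Si](C(C)C)(C(C)C)C(C)C)c3c2OC(C)(C)CC3)OC[C@@H]1C#C
A7 | alternative 3 | 9-bromo analogue of 21 (cis-pterocarpan, ring A phenol as triisopropylsilyl ether) | Brc1ccc2c(c1)O[C@@H]1c3c(cc(O[Si](C(C)C)(C(C)C)C(C)C)c4c3OC(C)(C)CC4)OC[C@H]21
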